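## Structural features

The target is a 2H-chromene: benzene ring A is fused through C4a–C8a to pyran ring B (O1, C2, C3=C4). Ring A is substituted everywhere except C7: hydroxyls at C5 and C8 (a para-hydroquinone pair), the (E)-3-(4-hydroxyphenyl)propenoyl group at C6 (a 2'-hydroxychalcone whose 2'-hydroxyl is the C5 OH), O1 at C8a and C4 at C4a. C2 is the only stereocentre. It is quaternary, carries O1, C3, a methyl group and the 4-hydroxy-4-methylpentyl chain, has the S configuration, and has no stereogenic neighbour. The fragile groups are the enone (conjugate addition, and closure of the C5 hydroxyl onto it to a flavanone), the electron-rich hydroquinone (oxidation), the tertiary alcohol of the chain (ionisation in acid), and the allylic C2–O1 bond, whose ionisation would racemise C2. The real difficulty is C2: methyl and CH2 differ too little for dependable face discrimination by a catalyst, so the centre is best bought and never disturbed. The second difficulty is the contiguous substitution of ring A. The key step uses two facts together. O1 is bonded to C8a, which lies para to the C6 carbonyl carbon, so a nucleofuge at C8a can be displaced by addition–elimination. The unit O–C2(CH3)(chain)–C3=C4 is, atom for atom and with the same S arrangement, the tertiary allylic alcohol of (S)-linalool.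

## Logic of the disconnections

**21 to 20.** The three phenolic O–H bonds are traced back to O–CH2OCH3 acetals. The phenols must be masked through the organolithium, Heck, alkoxide, Grignard and aldol steps, and one kind of acetal allows a single unmasking. The forward step must cleave three aryl acetals with acid that spares the tertiary alcohol, the C2–O1 bond and the enone.

**20 to 16 and 18.** The Cα=Cβ bond of the enone is cut. This splits off the whole cinnamoyl arm as an aldehyde and postpones the Michael acceptor to the penultimate step. The demand is an aldol condensation in which only one partner can enolise and dehydration gives the E-alkene.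

**16 to 15 to 14.** The bond between the carbonyl carbon and its methyl group is cut, so the ketone is traced to a formyl group at C6. The formyl group is wanted earlier because it is the strongest simple para acceptor and cannot be enolised by alkoxide. The forward steps are a methyl addition in the presence of a free tertiary alcohol and an oxidation that touches only the new benzylic carbinol.

**14 to 13.** The O1–C8a bond is cut. Ring B opens to an acyclic (Z)-styrenyl tertiary carbinol with fluorine on C8a, and the stereocentre becomes a carbinol carbon that can come from the chiral pool. The forward step needs the Z geometry, an alkoxide that survives next to an aldehyde, and enough activation of C8a by the para formyl group.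

**13 to 12.** No bond is cut; the alkene geometry is inverted. The convergent coupling of the next paragraph can only deliver the E-isomer, so a contra-thermodynamic E-to-Z isomerisation is required. It must leave the aldehyde, the aryl fluoride and the carbinol untouched.

**12 to 8 and 11.** The C4–C4a bond (aryl to vinyl) is cut. This gives two fragments of similar size, an aryl iodide and a terminal vinyl carbinol. The forward step must arylate the unsubstituted vinyl terminus only, which the lack of a hydrogen on the carbinol carbon secures.

**11 to 10 to 9.** The C–O bond of the chain hydroxyl is traced to the trisubstituted alkene of 9 through epoxide 10. The demand is chemoselectivity over the vinyl group and suppression of ether formation by the C3 hydroxyl.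

**8 to 3 (through 4 to 7), 2 and 1.** The C–I bond at the future C4a and the C–CHO bond at the future C6 are cut, then the C–Br bond and the two acetals. The halogen para to fluorine is placed by electrophilic substitution. The iodine between fluorine and an acetal oxygen is placed by deprotonation at the most acidic ring position. The formyl group must be masked in the flask while that deprotonation takes place, and the 2-fluoroaryllithium must be kept cold.

**18 to 17.** One O–CH2OCH3 bond is cut, so that the aldehyde partner does not become a deactivated phenoxide in the condensation.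

## Other disconnections considered

**Alternative 1:** The cut goes through O1–C2 and through the C1'–C2' bond of the side chain (chain atoms counted from C2). In the forward direction 3,6-dimethoxy-2-(3-methylbut-3-en-1-yl)phenol A1 would meet a divalent palladium catalyst carrying a chiral bis(oxazoline) ligand. The phenol oxygen adds to the coordinated 1,1-disubstituted alkene and closes ring B. The alkylpalladium formed has no β-hydrogen and is intercepted by methyl acrylate A2 in a Heck-type step, giving chroman ester A3 (R descriptor at C2, the same spatial arrangement as the target because the substituent priorities change).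

- In its favour: C2 is created by a catalyst from achiral material, so the enantiopurity does not depend on a natural source. The ester is a good handle for the chain (alkene reduction, double methyl addition).
- Better than the chosen plan: the key step builds one ring, two bonds and the stereocentre, against one ring and one bond in step 8.
- Against it here: the product is a chroman, so C3=C4 must be introduced late by benzylic dehydrogenation of a functionalised ring A. Ring A arrives without the C6 carbon, so an acylation must distinguish C6 from C7. The two O-methyl groups need a strong Lewis acid in the presence of the tertiary alcohol and the chromene.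
- Mechanistic comparison: the configuration rests on ligand control of an oxypalladation in which methyl and CH2 must be told apart. In the chosen plan it follows from retention at a bond that is never broken.
- Step economy: the steps to A1 and the many adjustments after A3 should make this route longer than 13 steps.

**Alternative 2:** The cut removes ring A altogether (C7–C8, C5–C6, C4a–C5). In the forward direction the dihydropyranyl methoxycarbene complex of zerovalent chromium A4 would react with tert-butyldimethyl(prop-2-yn-1-yloxy)silane A5 in a Dötz benzannulation. The alkyne inserts, a carbonyl ligand becomes C5, and electrocyclisation and tautomerisation give phenol A6.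

- In its favour: all six positions of ring A are fixed by the mechanism in one step, with the larger alkyne substituent next to the new phenol.
- Equal or slightly better than the chosen plan: regiocontrol of ring A does not depend on substituent-directed halogenation and metalation. The C5 hydroxyl and C8 oxygen are also differentiated, which the target does not need.
- Against it here: stoichiometric chromium carbonyl chemistry, a chroman oxidation level, a methyl ether at C8 and a CH2OSi group at C6 that still has to become the ketone.
- Structural comparison: the C2 problem is only moved, because A4 must already contain the quaternary centre in a dihydropyran that needs its own enantioselective synthesis. The chosen plan takes the centre ready-made from 9.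
- Step economy: clearly longer.

**Alternative 3:** The cut is C2–C3. In the forward direction aryl enol ether A7, which carries an ortho (Z)-vinylsilane, would be protonated at the terminal CH2. The resulting aryloxy oxocarbenium ion is attacked at C2 by the silicon-bearing alkene carbon, and loss of silicon gives chromene A8.

- In its favour: a C–C bond closes ring B, and ipso substitution fixes the position of the new alkene.
- Equal to the chosen plan: the 2H-chromene is obtained directly at the right oxidation level with C3=C4 in place.
- Against it here: C2 passes through a planar cation whose faces differ only by methyl versus CH2. Enantiocontrol would have to come from a chiral counter-anion with no help from the substrate, and the S configuration demanded for A8 is the least secure element.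
- Further drawbacks: the acid needed for protonation threatens the silyl ether and can hydrolyse the enol ether. Ring A again lacks the C6 carbon and carries methyl ethers.
- Mechanistic comparison: a cationic closure with external asymmetric induction, against an anionic addition–elimination with the configuration fixed beforehand.
- Step economy: the number of steps to the chromene would be similar, but C6 functionalisation and demethylation add steps afterwards.

Key step: step 8

Remark: (S)-(+)-linalool is taken as a commercial material of high enantiomeric purity; no bond to its carbinol carbon is broken, so the enantiomeric purity of the target should equal that of this starting material.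

## Route

Step 1
Reactants: 1 2-fluorobenzene-1,4-diol
Product: 2 2-fluoro-1,4-bis(methoxymethoxy)benzene
Conditions: MOMCl (2.6 equiv), EtN(i-Pr)2 (3 equiv), CH2Cl2, 0 °C → rt
Reagents that add atoms: chloromethyl methyl ether (MOMCl), COCCl
Why: Williamson-type O-alkylation of both phenols by the reactive α-chloro ether; the acetal ethers survive all later basic and organometallic steps and serve as directing groups for the metalation in step 3.

Step 2
Reactants: 2 2-fluoro-1,4-bis(methoxymethoxy)benzene
Product: 3 1-bromo-4-fluoro-2,5-bis(methoxymethoxy)benzene
Conditions: NBS (1.05 equiv), MeCN, 0 °C → rt, dark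
Reagents that add atoms: N-bromosuccinimide, O=C1CCC(=O)N1Br
Why: Electrophilic aromatic bromination; the position ortho to an acetal oxygen and para to fluorine is the most electron-rich, since one other open position is deactivated by the meta fluorine and the third is flanked on both sides.

Step 3
Reactants: 3 1-bromo-4-fluoro-2,5-bis(methoxymethoxy)benzene
Product: 8 4-fluoro-3-iodo-2,5-bis(methoxymethoxy)benzaldehyde, via aryllithium 4 (not isolated), via lithium aminoalkoxide 5 (not isolated), via ring-lithiated aminoalkoxide 6 (not isolated), via iodinated aminoalkoxide 7 (not isolated)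
Conditions: n-BuLi (1.05 equiv), THF, −78 °C; DMF (1.05 equiv), −78 °C; LiTMP (lithium 2,2,6,6-tetramethylpiperidide, 1.3 equiv, from the amine and n-BuLi), −78 °C; I2 (1.5 equiv), −78 °C; then H2O, aq. Na2S2O3
Reagents that add atoms: N,N-dimethylformamide, CN(C)C=O; iodine, II
Why: Bromine–lithium exchange and formylation give the tetrahedral adduct 5, which is stable at −78 °C and masks the formyl group in the flask; the hindered amide base then removes the most acidic ring proton, the one between fluorine and an acetal oxygen (directed ortho-metalation), and iodine traps the aryllithium. The 2-fluoroaryllithium 6 is kept at −78 °C so that it does not lose LiF, and aqueous work-up collapses 7 to the aldehyde.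

Step 4
Reactants: 9 (S)-linalool, (3S)-3,7-dimethylocta-1,6-dien-3-ol
Product: 10 (3S)-5-(3,3-dimethyloxiran-2-yl)-3-methylpent-1-en-3-ol (both configurations at the oxirane CH)
Conditions: mCPBA (1.05 equiv), CH2Cl2 / aq. NaHCO3 (two-phase), 0 °C
Reagents that add atoms: 3-chloroperoxybenzoic acid (mCPBA), OOC(=O)c1cccc(Cl)c1
Why: Prilezhaev epoxidation; the trisubstituted alkene is far more nucleophilic than the monosubstituted vinyl group, and the buffer keeps the hydroxy epoxide from cyclising. The oxirane CH centre disappears in step 5, and C3 is not touched.

Step 5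
Reactants: 10 (3S)-5-(3,3-dimethyloxiran-2-yl)-3-methylpent-1-en-3-ol
Product: 11 (3S)-3,7-dimethyloct-1-ene-3,7-diol
Conditions: LiAlH4 (1.5 equiv), THF, 0 °C → rt; aqueous work-up
Reagents that add atoms: none
Why: Hydride opens the trisubstituted epoxide by SN2 attack at its less substituted carbon, leaving the oxygen on the tertiary carbon (net Markovnikov hydration of the original alkene); the vinyl group is inert to the hydride.

Step 6
Reactants: 8 4-fluoro-3-iodo-2,5-bis(methoxymethoxy)benzaldehyde; 11 (3S)-3,7-dimethyloct-1-ene-3,7-diol
Product: 12 4-fluoro-3-[(1E,3S)-3,7-dihydroxy-3,7-dimethyloct-1-en-1-yl]-2,5-bis(methoxymethoxy)benzaldehyde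
Conditions: Pd(OAc)2 (5 mol %), n-Bu4NCl (1 equiv), NaHCO3 (2.5 equiv), DMF, 70 °C
Reagents that add atoms: none
Why: Mizoroki–Heck reaction under ligand-free phase-transfer conditions; the aryl group adds to the unsubstituted vinyl terminus, and because the carbinol carbon bears no hydrogen, syn β-hydride elimination can only give the E-styrene. The formyl group and both tertiary hydroxyls are tolerated.

Step 7
Reactants: 12 4-fluoro-3-[(1E,3S)-3,7-dihydroxy-3,7-dimethyloct-1-en-1-yl]-2,5-bis(methoxymethoxy)benzaldehyde
Product: 13 4-fluoro-3-[(1Z,3S)-3,7-dihydroxy-3,7-dimethyloct-1-en-1-yl]-2,5-bis(methoxymethoxy)benzaldehyde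
Conditions: fac-Ir(ppy)3 (1 mol %), degassed MeCN, blue LEDs (450 nm), rt
Reagents that add atoms: none
Why: Contra-thermodynamic E-to-Z isomerisation by triplet energy transfer; the E-styrene accepts energy from the excited sensitiser, whereas in the Z-isomer the doubly ortho-substituted ring is twisted out of conjugation by the cis carbinol, so its triplet energy is higher and it should accumulate. No bond to the stereocentre is touched, and unconverted 12 can be recovered and irradiated again.

Step 8
Reactants: 13 4-fluoro-3-[(1Z,3S)-3,7-dihydroxy-3,7-dimethyloct-1-en-1-yl]-2,5-bis(methoxymethoxy)benzaldehyde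
Product: 14 (2S)-2-(4-hydroxy-4-methylpentyl)-5,8-bis(methoxymethoxy)-2-methyl-2H-chromene-6-carbaldehyde
Conditions: KOt-Bu (2.2 equiv), THF (0.02 M), 0 °C → rt (to 50 °C if slow); aq. NH4Cl
Reagents that add atoms: none
Why: tert-Butoxide equilibrates with the tertiary hydroxyls, and the allylic potassium alkoxide adds to C8a to give a Meisenheimer complex whose charge is delocalised onto the oxygen of the para formyl group at C6; loss of fluoride then restores the aromatic ring (SNAr, addition–elimination). The closest known reaction type is the intramolecular SNAr etherification of alkoxides tethered to fluoroarenes that carry an ortho or para carbonyl group, as used for chromans and benzoxazines. Ring B closes in a 6-exo-trig-type mode, the attacked C8a being a ring atom of the arene and the electrons moving out of the forming ring. No stereocentre is created, and the C2–O bond stays intact throughout, so the S configuration of 13 passes into 14 with retention. The step needs geometric selectivity, which the Z-alkene supplies by holding the oxygen within bonding distance of C8a, while any E-isomer cannot reach and is recovered. It needs chemoselectivity between the two alkoxides, which ring size provides, since the chain alkoxide could only close a ten-membered ring, and high dilution suppresses intermolecular attack by it or by tert-butoxide at the doubly flanked C8a. Fluoride is the nucleofuge of choice because addition is rate-limiting, and the formyl group is both a strong para acceptor and non-enolisable, so the base finds no acidic C–H.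

Step 9
Reactants: 14 (2S)-2-(4-hydroxy-4-methylpentyl)-5,8-bis(methoxymethoxy)-2-methyl-2H-chromene-6-carbaldehyde
Product: 15 5-[(2S)-6-(1-hydroxyethyl)-5,8-bis(methoxymethoxy)-2-methyl-2H-chromen-2-yl]-2-methylpentan-2-ol (both configurations at the new carbinol carbon)
Conditions: MeMgBr (3 equiv), THF, −20 → 0 °C; then H2O
Reagents that add atoms: methylmagnesium bromide, C[Mg]Br
Why: Grignard 1,2-addition to the aldehyde after the first equivalent has deprotonated the tertiary alcohol; the new carbinol centre is formed without control, which does not matter because it is oxidised in step 10.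

Step 10
Reactants: 15 5-[(2S)-6-(1-hydroxyethyl)-5,8-bis(methoxymethoxy)-2-methyl-2H-chromen-2-yl]-2-methylpentan-2-ol
Product: 16 1-[(2S)-2-(4-hydroxy-4-methylpentyl)-5,8-bis(methoxymethoxy)-2-methyl-2H-chromen-6-yl]ethan-1-one
Conditions: Dess–Martin periodinane (1.3 equiv), CH2Cl2, 0 °C → rt
Reagents that add atoms: none
Why: Dess–Martin oxidation of the secondary benzylic alcohol to the aryl methyl ketone; the tertiary alcohol cannot be oxidised, and the chromene alkene and the acetals are inert.

Step 11
Reactants: 17 4-hydroxybenzaldehyde
Product: 18 4-(methoxymethoxy)benzaldehyde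
Conditions: MOMCl (1.3 equiv), EtN(i-Pr)2 (1.5 equiv), CH2Cl2, 0 °C → rt
Reagents that add atoms: chloromethyl methyl ether (MOMCl), COCCl
Why: O-alkylation of the phenol; without it the phenoxide would deactivate the aldehyde towards the enolate in step 12.

Step 12
Reactants: 16 1-[(2S)-2-(4-hydroxy-4-methylpentyl)-5,8-bis(methoxymethoxy)-2-methyl-2H-chromen-6-yl]ethan-1-one; 18 4-(methoxymethoxy)benzaldehyde
Product: 20 (2E)-1-[(2S)-2-(4-hydroxy-4-methylpentyl)-5,8-bis(methoxymethoxy)-2-methyl-2H-chromen-6-yl]-3-[4-(methoxymethoxy)phenyl]prop-2-en-1-one, via aldol adduct 19 (not isolated)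
Conditions: KOH (5 equiv), EtOH, rt
Reagents that add atoms: none
Why: Claisen–Schmidt condensation; only 16 can form an enolate and 18 has no α-hydrogen, and E1cB loss of water from the aldol adduct gives the conjugated E-enone as the thermodynamic isomer. All other groups are stable to base.

Step 13
Reactants: 20 (2E)-1-[(2S)-2-(4-hydroxy-4-methylpentyl)-5,8-bis(methoxymethoxy)-2-methyl-2H-chromen-6-yl]-3-[4-(methoxymethoxy)phenyl]prop-2-en-1-one
Product: 21 (2E)-1-[(2S)-5,8-dihydroxy-2-(4-hydroxy-4-methylpentyl)-2-methyl-2H-chromen-6-yl]-3-(4-hydroxyphenyl)prop-2-en-1-one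
Conditions: HCl (about 1 M, conc. aq. HCl in MeOH), rt → 35 °C, argon
Reagents that add atoms: none
Why: Acid-catalysed acetal exchange with methanol removes all three aryl methoxymethyl ethers; phenolic acetals cleave under acid mild enough for the tertiary alcohol and the chromene, and the lack of a hydroxyl at C7 should make flavanone formation slow. C2 is not involved.

## Compound list

1 | 2-fluorobenzene-1,4-diol | Oc1ccc(O)c(F)c1 | starting material
2 | 2-fluoro-1,4-bis(methoxymethoxy)benzene | COCOc1ccc(OCOC)c(F)c1 | intermediate
3 | 1-bromo-4-fluoro-2,5-bis(methoxymethoxy)benzene | COCOc1cc(Br)c(OCOC)cc1F | intermediate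
4 | [4-fluoro-2,5-bis(methoxymethoxy)phenyl]lithium (formed in the flask) | [Li]c1cc(OCOC)c(F)cc1OCOC | intermediate
5 | lithium (dimethylamino)[4-fluoro-2,5-bis(methoxymethoxy)phenyl]methanolate (formed in the flask) | [Li]OC(N(C)C)c1cc(OCOC)c(F)cc1OCOC | intermediate
6 | lithium (dimethylamino)[4-fluoro-3-lithio-2,5-bis(methoxymethoxy)phenyl]methanolate (formed in the flask) | [Li]OC(N(C)C)c1cc(OCOC)c(F)c([Li])c1OCOC | intermediate
7 | lithium (dimethylamino)[4-fluoro-3-iodo-2,5-bis(methoxymethoxy)phenyl]methanolate (formed in the flask) | [Li]OC(N(C)C)c1cc(OCOC)c(F)c(I)c1OCOC | intermediate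
8 | 4-fluoro-3-iodo-2,5-bis(methoxymethoxy)benzaldehyde | O=Cc1cc(OCOC)c(F)c(I)c1OCOC | intermediate
9 | (S)-linalool, (3S)-3,7-dimethylocta-1,6-dien-3-ol | CC(C)=CCC[C@@](O)(C)C=C | starting material
10 | (3S)-5-(3,3-dimethyloxiran-2-yl)-3-methylpent-1-en-3-ol (both configurations at the oxirane CH) | CC1(C)OC1CC[C@@](O)(C)C=C | intermediate
11 | (3S)-3,7-dimethyloct-1-ene-3,7-diol | CC(C)(O)CCC[C@@](O)(C)C=C | intermediate
12 | 4-fluoro-3-[(1E,3S)-3,7-dihydroxy-3,7-dimethyloct-1-en-1-yl]-2,5-bis(methoxymethoxy)benzaldehyde | CC(C)(O)CCC[C@@](O)(C)/C=C/c1c(OCOC)c(C=O)cc(OCOC)c1F | intermediate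
13 | 4-fluoro-3-[(1Z,3S)-3,7-dihydroxy-3,7-dimethyloct-1-en-1-yl]-2,5-bis(methoxymethoxy)benzaldehyde | CC(C)(O)CCC[C@@](O)(C)/C=C\c1c(OCOC)c(C=O)cc(OCOC)c1F | intermediate
14 | (2S)-2-(4-hydroxy-4-methylpentyl)-5,8-bis(methoxymethoxy)-2-methyl-2H-chromene-6-carbaldehyde | CC(C)(O)CCC[C@@]1(C)C=Cc2c(OCOC)c(C=O)cc(OCOC)c2O1 | intermediate
15 | 5-[(2S)-6-(1-hydroxyethyl)-5,8-bis(methoxymethoxy)-2-methyl-2H-chromen-2-yl]-2-methylpentan-2-ol (both configurations at the carbinol carbon) | CC(C)(O)CCC[C@@]1(C)C=Cc2c(OCOC)c(C(C)O)cc(OCOC)c2O1 | intermediate
16 | 1-[(2S)-2-(4-hydroxy-4-methylpentyl)-5,8-bis(methoxymethoxy)-2-methyl-2H-chromen-6-yl]ethan-1-one | CC(C)(O)CCC[C@@]1(C)C=Cc2c(OCOC)c(C(C)=O)cc(OCOC)c2O1 | intermediate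
17 | 4-hydroxybenzaldehyde | O=Cc1ccc(O)cc1 | starting material
18 | 4-(methoxymethoxy)benzaldehyde | O=Cc1ccc(OCOC)cc1 | intermediate
19 | 3-hydroxy-1-[(2S)-2-(4-hydroxy-4-methylpentyl)-5,8-bis(methoxymethoxy)-2-methyl-2H-chromen-6-yl]-3-[4-(methoxymethoxy)phenyl]propan-1-one (formed in the flask, both configurations at the carbinol carbon) | CC(C)(O)CCC[C@@]1(C)C=Cc2c(OCOC)c(C(=O)CC(O)c3ccc(OCOC)cc3)cc(OCOC)c2O1 | intermediate
20 | (2E)-1-[(2S)-2-(4-hydroxy-4-methylpentyl)-5,8-bis(methoxymethoxy)-2-methyl-2H-chromen-6-yl]-3-[4-(methoxymethoxy)phenyl]prop-2-en-1-one | CC(C)(O)CCC[C@@]1(C)C=Cc2c(OCOC)c(C(=O)/C=C/c3ccc(OCOC)cc3)cc(OCOC)c2O1 | intermediate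
21 | (2E)-1-[(2S)-5,8-dihydroxy-2-(4-hydroxy-4-methylpentyl)-2-methyl-2H-chromen-6-yl]-3-(4-hydroxyphenyl)prop-2-en-1-one | CC(C)(O)CCC[C@@]1(C)C=Cc2c(O)c(C(=O)/C=C/c3ccc(O)cc3)cc(O)c2O1 | target

## Step count and least certain steps

Total step count: 13. Longest linear sequence: 10 steps (steps 1, 2, 3, 6, 7, 8, 9, 10, 12, 13).

**Step 8 (key step).** Addition of the hindered tertiary alkoxide to C8a may be slow, because C8a is flanked on both sides and the ring carries two donor oxygens. Prolonged exposure to alkoxide would then let hydride-transfer and hemiacetal chemistry at the formyl group, or intermolecular etherification, compete with ring closure. Fallback: the same ring closure is carried out on a nitrile, which is a para acceptor of similar strength but inert to alkoxide and heat. It sets out from 12 and returns at 14. Oxidative amination of 12 (I2, aqueous NH3, THF, rt) should give 4-fluoro-3-[(1E,3S)-3,7-dihydroxy-3,7-dimethyloct-1-en-1-yl]-2,5-bis(methoxymethoxy)benzonitrile F1. Sensitised isomerisation as in step 7 should give the Z-isomer, 4-fluoro-3-[(1Z,3S)-3,7-dihydroxy-3,7-dimethyloct-1-en-1-yl]-2,5-bis(methoxymethoxy)benzonitrile F2. Closure with KOt-Bu in DMSO, which can now be heated to 60–80 °C, should give (2S)-2-(4-hydroxy-4-methylpentyl)-5,8-bis(methoxymethoxy)-2-methyl-2H-chromene-6-carbonitrile F3. Partial reduction with excess DIBAL-H at −78 °C and mild hydrolysis of the aldimine then leads to 14.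

**Step 3.** The second metalation may take place at the ring position next to the aminoalkoxide, or the 2-fluoroaryllithium may lose LiF before iodine is added; both follow from having two lithiations and a thermally fragile anion in one flask. Fallback: the iodine is introduced by electrophilic substitution directed by a free phenol. It sets out from 3 and returns at 8. Bromine–lithium exchange and DMF quench with aqueous work-up give 4-fluoro-2,5-bis(methoxymethoxy)benzaldehyde F4. The acetal ortho to the formyl group, the more labile of the two, is removed selectively with dilute methanolic HCl at 0 °C to give 4-fluoro-2-hydroxy-5-(methoxymethoxy)benzaldehyde F5. Iodination with N-iodosuccinimide in DMF occurs at the only position ortho to the free hydroxyl and gives 4-fluoro-2-hydroxy-3-iodo-5-(methoxymethoxy)benzaldehyde F6. Renewed alkylation with MOMCl and EtN(i-Pr)2 then gives 8.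

**Step 7.** The photostationary state may be unfavourable if sensitiser and substrate triplet energies are poorly matched, and the formyl-substituted arene may undergo its own excited-state reactions. Fallback: the Z geometry is set by syn semi-hydrogenation of an alkyne. It sets out from 11 and 8 and returns at 13.

- Silylation of 11 (TESOTf, 2,6-lutidine) gives (3S)-3,7-dimethyl-3,7-bis(triethylsilyloxy)oct-1-ene F7.
- Ozonolysis (O3, CH2Cl2, −78 °C; PPh3) gives (2S)-2,6-dimethyl-2,6-bis(triethylsilyloxy)heptanal F8, whose α-carbon is quaternary and cannot epimerise.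
- The Ohira–Bestmann reagent (K2CO3, MeOH) gives (3S)-3,7-dimethyl-3,7-bis(triethylsilyloxy)oct-1-yne F9.
- Fluoride (n-Bu4NF, THF) gives (3S)-3,7-dimethyloct-1-yne-3,7-diol F10.
- Sonogashira coupling with 8 (Pd(PPh3)2Cl2, CuI, Et3N) gives 4-fluoro-3-[(3S)-3,7-dihydroxy-3,7-dimethyloct-1-yn-1-yl]-2,5-bis(methoxymethoxy)benzaldehyde F11.
- Hydrogenation over Lindlar catalyst (Pd/CaCO3 poisoned with Pb(OAc)2, quinoline, H2) gives 13.

**Step 13.** The slowest of the three acetals may need more acid or time than the molecule tolerates. The possible failures are ionisation of the tertiary alcohol or of the C2–O1 bond, and closure of the freed C5 hydroxyl onto the enone. Fallback: the acetals are removed before the enone exists. It sets out from 16 and returns at 21. Dilute methanolic HCl on 16 (only two acetals, one accelerated by the ortho carbonyl group) gives 1-[(2S)-5,8-dihydroxy-2-(4-hydroxy-4-methylpentyl)-2-methyl-2H-chromen-6-yl]ethan-1-one F12. Claisen–Schmidt condensation of this ketone with unprotected 17 (excess KOH, EtOH/H2O, argon) then gives 21 directly. The condensation is expected to be slower because both partners are phenoxides.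

**Step 4.** The C3 hydroxyl may open the new epoxide intramolecularly (5-exo attack giving furanoid ethers), promoted by the carboxylic acid co-product or by silica during isolation. Fallback: the hydroxyl is capped first. It sets out from 9 and returns at 11. Acetylation (Ac2O, Et3N, DMAP) gives (3S)-3,7-dimethylocta-1,6-dien-3-yl acetate F13. Epoxidation with mCPBA gives (3S)-5-(3,3-dimethyloxiran-2-yl)-3-methylpent-1-en-3-yl acetate F14, which has no free hydroxyl to cyclise. LiAlH4 then opens the epoxide and cleaves the acetate in one operation to give 11.

## Further compounds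

F1 | step 8 | 4-fluoro-3-[(1E,3S)-3,7-dihydroxy-3,7-dimethyloct-1-en-1-yl]-2,5-bis(methoxymethoxy)benzonitrile | CC(C)(O)CCC[C@@](O)(C)/C=C/c1c(OCOC)c(C#N)cc(OCOC)c1F
F2 | step 8 | 4-fluoro-3-[(1Z,3S)-3,7-dihydroxy-3,7-dimethyloct-1-en-1-yl]-2,5-bis(methoxymethoxy)benzonitrile | CC(C)(O)CCC[C@@](O)(C)/C=C\c1c(OCOC)c(C#N)cc(OCOC)c1F
F3 | step 8 | (2S)-2-(4-hydroxy-4-methylpentyl)-5,8-bis(methoxymethoxy)-2-methyl-2H-chromene-6-carbonitrile | CC(C)(O)CCC[C@@]1(C)C=Cc2c(OCOC)c(C#N)cc(OCOC)c2O1
F4 | step 3 | 4-fluoro-2,5-bis(methoxymethoxy)benzaldehyde | O=Cc1cc(OCOC)c(F)cc1OCOC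
F5 | step 3 | 4-fluoro-2-hydroxy-5-(methoxymethoxy)benzaldehyde | O=Cc1cc(OCOC)c(F)cc1O
F6 | step 3 | 4-fluoro-2-hydroxy-3-iodo-5-(methoxymethoxy)benzaldehyde | O=Cc1cc(OCOC)c(F)c(I)c1O
F7 | step 7 | (3S)-3,7-dimethyl-3,7-bis(triethylsilyloxy)oct-1-ene | CC(C)(O[Si](CC)(CC)CC)CCC[C@@](O[Si](CC)(CC)CC)(C)C=C
F8 | step 7 | (2S)-2,6-dimethyl-2,6-bis(triethylsilyloxy)heptanal | CC(C)(O[Si](CC)(CC)CC)CCC[C@@](O[Si](CC)(CC)CC)(C)C=O
F9 | step 7 | (3S)-3,7-dimethyl-3,7-bis(triethylsilyloxy)oct-1-yne | CC(C)(O[Si](CC)(CC)CC)CCC[C@@](O[Si](CC)(CC)CC)(C)C#C
F10 | step 7 | (3S)-3,7-dimethyloct-1-yne-3,7-diol | CC(C)(O)CCC[C@@](O)(C)C#C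
F11 | step 7 | 4-fluoro-3-[(3S)-3,7-dihydroxy-3,7-dimethyloct-1-yn-1-yl]-2,5-bis(methoxymethoxy)benzaldehyde | CC(C)(O)CCC[C@@](O)(C)C#Cc1c(OCOC)c(C=O)cc(OCOC)c1F
F12 | step 13 | 1-[(2S)-5,8-dihydroxy-2-(4-hydroxy-4-methylpentyl)-2-methyl-2H-chromen-6-yl]ethan-1-one | CC(C)(O)CCC[C@@]1(C)C=Cc2c(O)c(C(C)=O)cc(O)c2O1
F13 | step 4 | (3S)-3,7-dimethylocta-1,6-dien-3-yl acetate | CC(C)=CCC[C@@](OC(C)=O)(C)C=C
F14 | step 4 | (3S)-5-(3,3-dimethyloxiran-2-yl)-3-methylpent-1-en-3-yl acetate (both configurations at the oxirane CH) | CC1(C)OC1CC[C@@](OC(C)=O)(C)C=C
A1 | alternative 1 | 3,6-dimethoxy-2-(3-methylbut-3-en-1-yl)phenol | C=C(C)CCc1c(O)c(OC)ccc1OC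
A2 | alternative 1 | methyl acrylate | C=CC(=O)OC
A3 | alternative 1 | methyl (2E)-4-[(2R)-5,8-dimethoxy-2-methyl-3,4-dihydro-2H-chromen-2-yl]but-2-enoate | COC(=O)/C=C/C[C@@]1(C)CCc2c(OC)ccc(OC)c2O1
A4 | alternative 2 | pentacarbonyl{methoxy[(2S)-2-methyl-2-(4-methyl-4-triethylsilyloxypentyl)-3,4-dihydro-2H-pyran-6-yl]methylidene}chromium | COC(C1=CCC[C@](C)(CCCC(C)(C)O[Si](CC)(CC)CC)O1)=[Cr](=C=O)(=C=O)(=C=O)(=C=O)=C=O
A5 | alternative 2 | tert-butyldimethyl(prop-2-yn-1-yloxy)silane | C#CCO[Si](C)(C)C(C)(C)C
A6 | alternative 2 | (2S)-6-[(tert-butyldimethylsilyloxy)methyl]-8-methoxy-2-methyl-2-[4-methyl-4-(triethylsilyloxy)pentyl]-3,4-dihydro-2H-chromen-5-ol | CC(C)(O[Si](CC)(CC)CC)CCC[C@@]1(C)CCc2c(O)c(CO[Si](C)(C)C(C)(C)C)cc(OC)c2O1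
A7 | alternative 3 | triethyl{[2-methyl-6-({3,6-dimethoxy-2-[(Z)-2-(trimethylsilyl)ethenyl]phenyl}oxy)hept-6-en-2-yl]oxy}silane | C=C(CCCC(C)(C)O[Si](CC)(CC)CC)Oc1c(OC)ccc(OC)c1/C=C\[Si](C)(C)C
A8 | alternative 3 | (2S)-5,8-dimethoxy-2-methyl-2-[4-methyl-4-(triethylsilyloxy)pentyl]-2H-chromene | CC(C)(O[Si](CC)(CC)CC)CCC[C@@]1(C)C=Cc2c(OC)ccc(OC)c2O1
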